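**Plan**
- Retrosynthetic cuts, in order: (a) CO2H back to a PMB-protected CH2OH (oxidation level only); (b) the CH2–CH2 bond between the exocyclic methylene on ring C5 and C1 of the farnesyl chain, giving an α-sulfonyl carbanion and (2E,6E)-farnesyl bromide; (c) ring C2–C(alkenyl), giving a ring oxocarbenium ion and an alkenyltrifluoroborate; (d) ring O1–C2, giving a lactol from ozonolysis; (e) C5–CH2S, an Evans alkylation.
- Forward order: the C5 stereocentre is made on an acyclic hexenoyl imide; the oxane ring (O1, C2–C6) arises by lactolisation after ozonolysis; the C2 alkenyl group is added to the ring oxocarbenium ion; the C15 chain is then joined; the sulfonyl helper is removed and the acrylic acid is unveiled last.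
- Stereochemistry: C5 (R) comes from the (R)-4-benzyloxazolidinone auxiliary. C2 (R) comes from axial attack on the half-chair oxocarbenium ion with the C5 substituent pseudo-equatorial, which gives the less stable 2,5-cis ring under kinetic control. The 3E,7E alkenes are carried unchanged from farnesyl bromide.
- Enabling feature: the exocyclic CH2 on ring C5 is a primary carbon whose β-carbon (C5) bears only C and H, and its bond partner is the primary allylic C1 next to the C=C(CH3) alkene of an all-E farnesyl unit. A sulfonyl-stabilised carbanion on that CH2 therefore has no β-leaving group and can take the allylic bromide by direct SN2 at C1, with no allylic transposition and no E/Z change, while the cis oxane ring is a spectator.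
- The acrylate is carried as a PMB-protected 2-substituted allyl alcohol, because an acrylate would be a Michael acceptor for the carbanion; nucleophilic base is kept away from the finished acrylate so that the cis ring cannot open and re-close.

Key step: step 10

Assumption: the SMILES is read as the (2R,5R) isomer, i.e. the 2,5-cis-disubstituted oxane with a 3E,7E side chain, so the ring stereochemistry has to be made under kinetic and not thermodynamic control.

Step 1
Reactants: 1 hex-5-enoic acid; 2 (R)-4-benzyl-1,3-oxazolidin-2-one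
Product: 4 (R)-4-benzyl-3-(hex-5-enoyl)-1,3-oxazolidin-2-one, via hex-5-enoic pivalic anhydride 3 (not isolated)
Conditions: PivCl, Et3N, THF, −20 °C; then LiCl, 2, −20 °C → rt
Reagents that add atoms: none
Why: Mixed-anhydride N-acylation of the oxazolidinone (LiCl-accelerated) is the standard way to load an Evans auxiliary; no stereocentre is formed.

Step 2
Reactants: 4 (R)-4-benzyl-3-(hex-5-enoyl)-1,3-oxazolidin-2-one; 5 chloromethyl phenyl sulfide
Product: 7 (R)-4-benzyl-3-[(2R)-2-[(phenylsulfanyl)methyl]hex-5-enoyl]-1,3-oxazolidin-2-one, via chlorotitanium (Z)-enolate 6 (not isolated)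
Conditions: TiCl4 (1.05 equiv), i-Pr2NEt (1.1 equiv), CH2Cl2, 0 °C; then 5, 0 °C → rt
Reagents that add atoms: none
Why: Evans alkylation of the chelated (Z)-titanium enolate with an SN1-type electrophile: TiCl4 ionises the α-chloro sulfide to a thionium ion, which is attacked on the enolate face opposite the benzyl group and should set the (2R) centre that becomes ring C5.

Step 3
Reactants: 7 (R)-4-benzyl-3-[(2R)-2-[(phenylsulfanyl)methyl]hex-5-enoyl]-1,3-oxazolidin-2-one
Product: 8 (2R)-2-[(phenylsulfanyl)methyl]hex-5-en-1-ol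
Conditions: LiBH4, MeOH (1 equiv), THF, 0 °C
Reagents that add atoms: none
Why: Reductive removal of the Evans auxiliary with LiBH4 gives the primary alcohol (the future C6–O1) without touching sulfide or alkene and cannot epimerise the new centre, which is no longer α to a carbonyl.

Step 4
Reactants: 8 (2R)-2-[(phenylsulfanyl)methyl]hex-5-en-1-ol
Product: 9 (2R)-2-[(phenylsulfonyl)methyl]hex-5-en-1-ol
Conditions: (NH4)6Mo7O24·4H2O (cat.), 30% aq H2O2, EtOH, 0 °C → rt
Reagents that add atoms: hydrogen peroxide, OO
Why: Molybdate-catalysed sulfide-to-sulfone oxidation is chemoselective in the presence of an unactivated terminal alkene and a primary alcohol; the sulfone survives ozone, cannot bridge to C2 at the oxocarbenium stage as a sulfide would, and later acidifies the adjacent CH2.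

Step 5
Reactants: 9 (2R)-2-[(phenylsulfonyl)methyl]hex-5-en-1-ol
Product: 12 (5R)-5-[(phenylsulfonyl)methyl]oxan-2-ol (anomer mixture), via ozonide 10 (not isolated), via hydroxy aldehyde 11 (not isolated)
Conditions: O3, CH2Cl2, −78 °C; then PPh3, −78 °C → rt
Reagents that add atoms: ozone, [O-][O+]=O
Why: Ozonolysis with reductive work-up cleaves the terminal alkene to the 5-hydroxy aldehyde, which should close spontaneously to the six-membered lactol and so forms the oxane ring; the stereocentre is not involved.

Step 6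
Reactants: 12 (5R)-5-[(phenylsulfonyl)methyl]oxan-2-ol
Product: 13 (5R)-5-[(phenylsulfonyl)methyl]oxan-2-yl acetate (anomer mixture)
Conditions: Ac2O, pyridine, DMAP (cat.), CH2Cl2, 0 °C
Reagents that add atoms: acetic anhydride, CC(=O)OC(C)=O
Why: Acetylation of the lactol gives an anomeric acetate, a standard oxocarbenium precursor; the anomer ratio is of no consequence because both anomers give the same cation.

Step 7
Reactants: 14 2,3-dibromoprop-1-ene; 15 4-methoxybenzyl alcohol
Product: 17 1-{[(2-bromoprop-2-en-1-yl)oxy]methyl}-4-methoxybenzene, via sodium 4-methoxybenzyl oxide 16 (not isolated)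
Conditions: NaH, THF, 0 °C; then 14, 0 °C → rt
Reagents that add atoms: none
Why: Williamson ether synthesis at the allylic bromide (SN2 and SN2′ give the same product); the vinylic bromide is inert to the alkoxide.

Step 8
Reactants: 17 1-{[(2-bromoprop-2-en-1-yl)oxy]methyl}-4-methoxybenzene
Product: 20 potassium trifluoro{3-[(4-methoxybenzyl)oxy]prop-1-en-2-yl}borate, via alkenyllithium 18 (not isolated), via lithium trimethoxyborate 19 (not isolated)
Conditions: t-BuLi (2 equiv), Et2O, −78 °C; B(OMe)3, −78 °C → rt; then aq KHF2, MeOH, rt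
Reagents that add atoms: trimethyl borate, COB(OC)OC; potassium hydrogen difluoride, [K+].F.[F-]
Why: Bromine–lithium exchange, borate formation and KHF2 treatment is the standard route to an air-stable alkenyltrifluoroborate; the low temperature is meant to suppress β-elimination of the alkoxide from the alkenyllithium.

Step 9
Reactants: 13 (5R)-5-[(phenylsulfonyl)methyl]oxan-2-yl acetate; 20 potassium trifluoro{3-[(4-methoxybenzyl)oxy]prop-1-en-2-yl}borate
Product: 23 (2R,5R)-2-{3-[(4-methoxybenzyl)oxy]prop-1-en-2-yl}-5-[(phenylsulfonyl)methyl]oxane, via alkenyldifluoroborane 21 (not isolated), via oxocarbenium ion 22 (not isolated)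
Conditions: BF3·OEt2 (2 equiv), CH2Cl2, −40 → 0 °C
Reagents that add atoms: none
Why: Lewis-acid C-glycosylation with an organotrifluoroborate: BF3 turns the borate into the alkenyldifluoroborane, which ionises the acetate and transfers its alkenyl group through the boron-bound carbon to the half-chair oxocarbenium ion; axial attack on the conformer with the C5 substituent pseudo-equatorial should give the 2,5-cis (2R,5R) ring, and the non-basic reagent leaves the acidic α-sulfonyl CH2 untouched.

Step 10
Reactants: 23 (2R,5R)-2-{3-[(4-methoxybenzyl)oxy]prop-1-en-2-yl}-5-[(phenylsulfonyl)methyl]oxane; 24 (2E,6E)-farnesyl bromide [(2E,6E)-1-bromo-3,7,11-trimethyldodeca-2,6,10-triene]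
Product: 26 (2R,5R)-2-{3-[(4-methoxybenzyl)oxy]prop-1-en-2-yl}-5-[(3E,7E)-4,8,12-trimethyl-1-(phenylsulfonyl)trideca-3,7,11-trien-1-yl]oxane (epimers at the sulfonyl carbon), via α-lithio sulfone 25 (not isolated)
Conditions: n-BuLi (1.05 equiv), THF, −78 °C; then 24, −78 → −20 °C
Reagents that add atoms: none
Why: n-BuLi deprotonates the exocyclic CH2 between ring C5 and the sulfonyl group, the only strongly acidic site, and the α-sulfonyl carbanion 25 displaces bromide from the primary allylic C1 of 24 by direct SN2, forming the C–C bond that unites the oxane with the C15 chain. The closest known reaction type is the alkylation of sulfone-stabilised carbanions with allylic halides used in isoprenoid chain assembly (Julia-type sulfone coupling). No ring is closed and the oxane is a spectator; the only new stereocentre is the sulfonyl-bearing carbon, formed without control as an inconsequential epimer mixture and erased in step 11, while C2 and C5 carry no hydrogen of comparable acidity and should keep their configuration. The step needs α- over γ-attack and retention of the 2E,6E geometry: the unhindered primary C1 against the fully substituted C3 secures the first, and the non-ionising SN2 pathway at low temperature secures the second. It also needs a carbanion that does not destroy its own substrate: its β-carbon (C5) bears only C and H so no β-elimination is possible, the ring oxygen is a γ-alkoxide too poor to leave, and the acrylate is masked as a PMB allyl ether that is no Michael acceptor. Monoalkylation should follow from one equivalent of base and the greater hindrance of the substituted α-carbon in 26.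

Step 11
Reactants: 26 (2R,5R)-2-{3-[(4-methoxybenzyl)oxy]prop-1-en-2-yl}-5-[(3E,7E)-4,8,12-trimethyl-1-(phenylsulfonyl)trideca-3,7,11-trien-1-yl]oxane
Product: 27 (2R,5R)-2-{3-[(4-methoxybenzyl)oxy]prop-1-en-2-yl}-5-[(3E,7E)-4,8,12-trimethyltrideca-3,7,11-trien-1-yl]oxane
Conditions: Mg turnings, MeOH, rt → 50 °C
Reagents that add atoms: none
Why: Reductive desulfonylation by electron transfer from Mg in MeOH cleaves the alkyl–sulfonyl bond and protonates the resulting carbanion, which removes the helper and its stereocentre while isolated alkenes and the PMB ether should be untouched.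

Step 12
Reactants: 27 (2R,5R)-2-{3-[(4-methoxybenzyl)oxy]prop-1-en-2-yl}-5-[(3E,7E)-4,8,12-trimethyltrideca-3,7,11-trien-1-yl]oxane
Product: 28 2-[(2R,5R)-5-[(3E,7E)-4,8,12-trimethyltrideca-3,7,11-trien-1-yl]oxan-2-yl]prop-2-en-1-ol
Conditions: DDQ, CH2Cl2/pH 7 buffer, 0 °C
Reagents that add atoms: none
Why: Oxidative PMB cleavage with DDQ (benzylic hydride abstraction, then hydrolysis) under buffered conditions should free the allylic alcohol without oxidising the isolated trisubstituted alkenes.

Step 13
Reactants: 28 2-[(2R,5R)-5-[(3E,7E)-4,8,12-trimethyltrideca-3,7,11-trien-1-yl]oxan-2-yl]prop-2-en-1-ol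
Product: 29 2-[(2R,5R)-5-[(3E,7E)-4,8,12-trimethyltrideca-3,7,11-trien-1-yl]oxan-2-yl]prop-2-enal
Conditions: MnO2 (excess), CH2Cl2, rt
Reagents that add atoms: none
Why: MnO2 oxidises allylic alcohols selectively to enals under neutral conditions, so the cis ring and the polyene should be unaffected.

Step 14
Reactants: 29 2-[(2R,5R)-5-[(3E,7E)-4,8,12-trimethyltrideca-3,7,11-trien-1-yl]oxan-2-yl]prop-2-enal
Product: 30 rhopaloic acid B [2-[(2R,5R)-5-[(3E,7E)-4,8,12-trimethyltrideca-3,7,11-trien-1-yl]oxan-2-yl]prop-2-enoic acid]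
Conditions: NaClO2, NaH2PO4, 2-methyl-2-butene (large excess), t-BuOH/H2O, 0 °C → rt
Reagents that add atoms: sodium chlorite, [Na+].[O-]Cl=O
Why: Pinnick oxidation converts the enal to the acrylic acid under mildly acidic, non-nucleophilic conditions that avoid addition–elimination ring opening and C2 epimerisation, with excess 2-methyl-2-butene taking up the hypochlorous acid that would otherwise attack the chain alkenes.

**Compound list**
1 | hex-5-enoic acid | C=CCCCC(=O)O | starting material
2 | (R)-4-benzyl-1,3-oxazolidin-2-one | O=C1N[C@H](Cc2ccccc2)CO1 | starting material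
3 | hex-5-enoic pivalic anhydride | C=CCCCC(=O)OC(=O)C(C)(C)C | intermediate
4 | (R)-4-benzyl-3-(hex-5-enoyl)-1,3-oxazolidin-2-one | C=CCCCC(=O)N1[C@H](Cc2ccccc2)COC1=O | intermediate
5 | chloromethyl phenyl sulfide | ClCSc1ccccc1 | starting material
6 | trichlorotitanium (Z)-enolate of 4 | C=CCC/C=C(\O[Ti](Cl)(Cl)Cl)N1[C@H](Cc2ccccc2)COC1=O | intermediate
7 | (R)-4-benzyl-3-[(2R)-2-[(phenylsulfanyl)methyl]hex-5-enoyl]-1,3-oxazolidin-2-one | C=CCC[C@@H](CSc1ccccc1)C(=O)N1[C@H](Cc2ccccc2)COC1=O | intermediate
8 | (2R)-2-[(phenylsulfanyl)methyl]hex-5-en-1-ol | C=CCC[C@@H](CSc1ccccc1)CO | intermediate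
9 | (2R)-2-[(phenylsulfonyl)methyl]hex-5-en-1-ol | C=CCC[C@@H](CS(=O)(=O)c1ccccc1)CO | intermediate
10 | ozonide of 9 (3-substituted 1,2,4-trioxolane) | O1OC(CC[C@@H](CS(=O)(=O)c2ccccc2)CO)OC1 | intermediate
11 | (4R)-5-hydroxy-4-[(phenylsulfonyl)methyl]pentanal | O=CCC[C@@H](CS(=O)(=O)c1ccccc1)CO | intermediate
12 | (5R)-5-[(phenylsulfonyl)methyl]oxan-2-ol (anomer mixture) | OC1CC[C@@H](CS(=O)(=O)c2ccccc2)CO1 | intermediate
13 | (5R)-5-[(phenylsulfonyl)methyl]oxan-2-yl acetate (anomer mixture) | CC(=O)OC1CC[C@@H](CS(=O)(=O)c2ccccc2)CO1 | intermediate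
14 | 2,3-dibromoprop-1-ene | C=C(Br)CBr | starting material
15 | 4-methoxybenzyl alcohol | COc1ccc(CO)cc1 | starting material
16 | sodium 4-methoxybenzyl oxide | COc1ccc(C[O-])cc1.[Na+] | intermediate
17 | 1-{[(2-bromoprop-2-en-1-yl)oxy]methyl}-4-methoxybenzene | C=C(Br)COCc1ccc(OC)cc1 | intermediate
18 | {3-[(4-methoxybenzyl)oxy]prop-1-en-2-yl}lithium | [Li]C(=C)COCc1ccc(OC)cc1 | intermediate
19 | lithium trimethoxy{3-[(4-methoxybenzyl)oxy]prop-1-en-2-yl}borate | C=C(COCc1ccc(OC)cc1)[B-](OC)(OC)OC.[Li+] | intermediate
20 | potassium trifluoro{3-[(4-methoxybenzyl)oxy]prop-1-en-2-yl}borate | C=C(COCc1ccc(OC)cc1)[B-](F)(F)F.[K+] | intermediate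
21 | difluoro{3-[(4-methoxybenzyl)oxy]prop-1-en-2-yl}borane | C=C(COCc1ccc(OC)cc1)B(F)F | intermediate
22 | (3R)-3-[(phenylsulfonyl)methyl]-3,4,5,6-tetrahydro-2H-pyran-1-ium (oxocarbenium ion from 13) | [O+]1=CCC[C@@H](CS(=O)(=O)c2ccccc2)C1 | intermediate
23 | (2R,5R)-2-{3-[(4-methoxybenzyl)oxy]prop-1-en-2-yl}-5-[(phenylsulfonyl)methyl]oxane | C=C(COCc1ccc(OC)cc1)[C@H]1CC[C@@H](CS(=O)(=O)c2ccccc2)CO1 | intermediate
24 | (2E,6E)-farnesyl bromide | BrC/C=C(\C)CC/C=C(\C)CCC=C(C)C | starting material
25 | α-lithio sulfone from 23 | C=C(COCc1ccc(OC)cc1)[C@H]1CC[C@@H](C([Li])S(=O)(=O)c2ccccc2)CO1 | intermediate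
26 | (2R,5R)-2-{3-[(4-methoxybenzyl)oxy]prop-1-en-2-yl}-5-[(3E,7E)-4,8,12-trimethyl-1-(phenylsulfonyl)trideca-3,7,11-trien-1-yl]oxane (epimers at the sulfonyl carbon) | C=C(COCc1ccc(OC)cc1)[C@H]1CC[C@@H](C(C/C=C(\C)CC/C=C(\C)CCC=C(C)C)S(=O)(=O)c2ccccc2)CO1 | intermediate
27 | (2R,5R)-2-{3-[(4-methoxybenzyl)oxy]prop-1-en-2-yl}-5-[(3E,7E)-4,8,12-trimethyltrideca-3,7,11-trien-1-yl]oxane | C=C(COCc1ccc(OC)cc1)[C@H]1CC[C@@H](CC/C=C(\C)CC/C=C(\C)CCC=C(C)C)CO1 | intermediate
28 | 2-[(2R,5R)-5-[(3E,7E)-4,8,12-trimethyltrideca-3,7,11-trien-1-yl]oxan-2-yl]prop-2-en-1-ol | C=C(CO)[C@H]1CC[C@@H](CC/C=C(\C)CC/C=C(\C)CCC=C(C)C)CO1 | intermediate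
29 | 2-[(2R,5R)-5-[(3E,7E)-4,8,12-trimethyltrideca-3,7,11-trien-1-yl]oxan-2-yl]prop-2-enal | C=C(C=O)[C@H]1CC[C@@H](CC/C=C(\C)CC/C=C(\C)CCC=C(C)C)CO1 | intermediate
30 | rhopaloic acid B, 2-[(2R,5R)-5-[(3E,7E)-4,8,12-trimethyltrideca-3,7,11-trien-1-yl]oxan-2-yl]prop-2-enoic acid | C=C(C(=O)O)[C@H]1CC[C@@H](CC/C=C(\C)CC/C=C(\C)CCC=C(C)C)CO1 | target

**Summary**
Total step count: 14. Longest linear sequence: 12 steps (steps 1–6 and 9–14, from hex-5-enoic acid); steps 7–8 form a two-step side branch.

The three steps most likely to fail: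

Step 9. Alkenyl transfer from the hindered 1,1-disubstituted alkenylborane may be slow, so that the oxocarbenium ion loses a proton to the enol ether. Facial selectivity may also be eroded if a sulfonyl oxygen stabilises the conformer with the C5 substituent pseudo-axial. The fallback sets C2 by reagent control and closes the ring at O1–C6 instead of forming a bond at C2. It sets out from lactol 12: Nozaki–Hiyama–Kishi addition of bromide 17 (CrCl2, cat. NiCl2, DMF) to the open hydroxy-aldehyde form should give (2R)-6-{[(4-methoxybenzyl)oxy]methyl}-2-[(phenylsulfonyl)methyl]hept-6-ene-1,5-diol F1 as a mixture of C5 epimers. MnO2 should oxidise only the allylic secondary alcohol to (6R)-7-hydroxy-2-{[(4-methoxybenzyl)oxy]methyl}-6-[(phenylsulfonyl)methyl]hept-1-en-3-one F2. Corey–Bakshi–Shibata reduction ((S)-Me-CBS, catecholborane, toluene, −78 °C) should then give (2R,5R)-6-{[(4-methoxybenzyl)oxy]methyl}-2-[(phenylsulfonyl)methyl]hept-6-ene-1,5-diol F3. Tf2O and 2,6-lutidine at −78 °C should sulfonylate the primary hydroxyl to (2R,5R)-5-hydroxy-6-{[(4-methoxybenzyl)oxy]methyl}-2-[(phenylsulfonyl)methyl]hept-6-en-1-yl trifluoromethanesulfonate F4, which on warming closes by 6-exo-tet attack of the secondary hydroxyl, with retention at both centres, and comes back to the route at 23.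

Step 2. The thionium ion from 5 may be captured sluggishly or with reduced facial control, and the chloro sulfide may self-condense under TiCl4. The fallback replaces direct thiomethylation by hydroxymethylation followed by C–O to C–S exchange. It sets out from imide 4: the same titanium enolate is treated with s-trioxane (TiCl4, i-Pr2NEt, CH2Cl2, 0 °C) to give (R)-4-benzyl-3-[(2S)-2-(hydroxymethyl)hex-5-enoyl]-1,3-oxazolidin-2-one F5, and Hata thioetherification (PhSSPh, n-Bu3P, THF) should convert the primary alcohol into the phenyl sulfide and come back to the route at 7.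

Step 8. The 2-lithioallyl ether 18 can lose 4-methoxybenzyl oxide by β-elimination (allene formation) before it is trapped by the borate ester. The fallback uses palladium-catalysed borylation instead of bromine–lithium exchange. It sets out from bromide 17: Miyaura borylation (B2pin2, PdCl2(PPh3)2, PPh3, KOPh, toluene, 50 °C) should give 2-{3-[(4-methoxybenzyl)oxy]prop-1-en-2-yl}-4,4,5,5-tetramethyl-1,3,2-dioxaborolane F6, which aqueous KHF2 in MeOH should convert into the trifluoroborate, coming back to the route at 20.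

Further compounds
F1 | step 9 | (2R)-6-{[(4-methoxybenzyl)oxy]methyl}-2-[(phenylsulfonyl)methyl]hept-6-ene-1,5-diol (C5 epimers) | C=C(COCc1ccc(OC)cc1)C(O)CC[C@@H](CS(=O)(=O)c2ccccc2)CO
F2 | step 9 | (6R)-7-hydroxy-2-{[(4-methoxybenzyl)oxy]methyl}-6-[(phenylsulfonyl)methyl]hept-1-en-3-one | C=C(COCc1ccc(OC)cc1)C(=O)CC[C@@H](CS(=O)(=O)c2ccccc2)CO
F3 | step 9 | (2R,5R)-6-{[(4-methoxybenzyl)oxy]methyl}-2-[(phenylsulfonyl)methyl]hept-6-ene-1,5-diol | C=C(COCc1ccc(OC)cc1)[C@H](O)CC[C@@H](CS(=O)(=O)c2ccccc2)CO
F4 | step 9 | (2R,5R)-5-hydroxy-6-{[(4-methoxybenzyl)oxy]methyl}-2-[(phenylsulfonyl)methyl]hept-6-en-1-yl trifluoromethanesulfonate | C=C(COCc1ccc(OC)cc1)[C@H](O)CC[C@@H](CS(=O)(=O)c2ccccc2)COS(=O)(=O)C(F)(F)F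
F5 | step 2 | (R)-4-benzyl-3-[(2S)-2-(hydroxymethyl)hex-5-enoyl]-1,3-oxazolidin-2-one | C=CCC[C@@H](CO)C(=O)N1[C@H](Cc2ccccc2)COC1=O
F6 | step 8 | 2-{3-[(4-methoxybenzyl)oxy]prop-1-en-2-yl}-4,4,5,5-tetramethyl-1,3,2-dioxaborolane | C=C(COCc1ccc(OC)cc1)B1OC(C)(C)C(C)(C)O1
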